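## Retrosynthetic overview

- Target 24 ← shift of the exocyclic alkene (C8(17) → C7) and reduction of the C3 ketone of the bicyclic ketol 22.
- 22 ← one Lewis-acid cascade on the acyclic α-ketoaldehyde 21. Ring A closes first through the C1–C2 bond (aldehyde carbon C2 attacked by the CH2 terminus C1 of the isopropenyl group on C5). Ring B closes second through C9–C10 (allylsilane onto the C10 cation).
- Enabling feature: the C2/C3 1,2-dicarbonyl hangs on C4, next to the C5 stereocentre. C5 carries both the C10(C20)=C1 isopropenyl group and the C6–C7 tether to the C8=C9 allylsilane, so one cation relay builds rings A and B and sets C2, C10 and C9 from C5.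
- 21 ← C9–C11 Negishi coupling of alkenyl iodide 11 (C5 from (S)-limonene) with zinc reagent 17 (C13 from the (R)-3-methylglutarate half ester 12), then a one-carbon extension (C2).

Key step: step 14

Assumption: atoms are numbered as in the labdane skeleton (C1–C20) throughout, and the chiral-pool materials 1 and 12 are taken as single enantiomers, because the centres they supply (C5 and C13) are too far apart for later upgrading.

## Route

Step 1
Reactants: 1 (S)-(−)-limonene
Product: 2 (4S)-limonene 1,2-oxide (cis/trans mixture)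
Conditions: mCPBA (1.0 equiv), CH2Cl2, 0 °C
Reagents that add atoms: mCPBA (3-chloroperoxybenzoic acid), OOC(=O)c1cccc(Cl)c1
Why: Prilezhaev epoxidation should select the electron-richer trisubstituted ring alkene over the isopropenyl group; the new epoxide centres are destroyed in step 2 and C4 of limonene (future C5) is untouched.

Step 2
Reactants: 2 (4S)-limonene 1,2-oxide
Product: 3 (3S)-6-oxo-3-(prop-1-en-2-yl)heptanal
Conditions: H5IO6 (1.1 equiv), THF/H2O, 0 °C to rt
Reagents that add atoms: water, O
Why: Periodic acid should hydrolyse the epoxide to the glycol and cleave it in the same pot (Malaprade glycol cleavage), leaving the stereocentre intact.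

Step 3
Reactants: 3 (3S)-6-oxo-3-(prop-1-en-2-yl)heptanal
Product: 4 (5S)-7,7-dimethoxy-5-(prop-1-en-2-yl)heptan-2-one
Conditions: HC(OMe)3, MeOH, PPTS (cat.), rt
Reagents that add atoms: trimethyl orthoformate, COC(OC)OC; methanol, CO
Why: Acid-catalysed acetalisation with orthoformate as water scavenger is much faster for the aldehyde than for the methyl ketone (chemoselective protection).

Step 4
Reactants: 4 (5S)-7,7-dimethoxy-5-(prop-1-en-2-yl)heptan-2-one
Product: 6 (5S)-7,7-dimethoxy-5-(prop-1-en-2-yl)hept-1-yne, via enol phosphate 5 (not isolated)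
Conditions: LiN(i-Pr)2 (1.05 equiv), THF, −78 °C; ClP(O)(OEt)2, −78 °C to rt; LiN(i-Pr)2 (2.3 equiv), −78 °C to rt; H2O
Reagents that add atoms: none
Why: Kinetic enolisation on the methyl side, O-phosphorylation and base-induced elimination of the enol phosphate (Negishi alkyne synthesis from a methyl ketone) should give the terminal alkyne whose sp carbons become C8 and C9.

Step 5
Reactants: 6 (5S)-7,7-dimethoxy-5-(prop-1-en-2-yl)hept-1-yne
Product: 8 [(2Z,5S)-2-(iodomethylidene)-7,7-dimethoxy-5-(prop-1-en-2-yl)heptyl]trimethylsilane, via alkenylcopper 7 (not isolated)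
Conditions: Me3SiCH2MgCl, CuBr·SMe2, Et2O/Me2S, −45 °C; 6, −25 °C; then I2, THF, −78 to 0 °C
Reagents that add atoms: (trimethylsilyl)methylmagnesium chloride, C[Si](C)(C)C[Mg]Cl; iodine, II
Why: Syn-carbocupration of the terminal alkyne puts copper on the terminal carbon and the silylmethyl group on the internal one, and iodinolysis with retention should give the alkenyl iodide with C7 trans to iodine, the geometry that later places C11 equatorial.

Step 6
Reactants: 8 [(2Z,5S)-2-(iodomethylidene)-7,7-dimethoxy-5-(prop-1-en-2-yl)heptyl]trimethylsilane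
Product: 9 (3S,6Z)-7-iodo-3-(prop-1-en-2-yl)-6-[(trimethylsilyl)methyl]hept-6-enal
Conditions: oxalic acid (10% aq.), THF, rt
Reagents that add atoms: water, O
Why: Mild aqueous acid should hydrolyse the dimethyl acetal (acetal hydrolysis) without protodesilylating the allylsilane.

Step 7
Reactants: 9 (3S,6Z)-7-iodo-3-(prop-1-en-2-yl)-6-[(trimethylsilyl)methyl]hept-6-enal
Product: 11 (3R,6Z)-7-iodo-2,2-dimethyl-3-(prop-1-en-2-yl)-6-[(trimethylsilyl)methyl]hept-6-enal, via monomethyl aldehyde 10 (not isolated)
Conditions: KOt-Bu (3 equiv), MeI (6 equiv), THF, 0 °C to rt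
Reagents that add atoms: iodomethane, CI
Why: Exhaustive C-methylation of the aldehyde enolate (enolate alkylation) should build the C4 gem-dimethyl group; the β-stereocentre is not enolisable and only its descriptor changes, and the product cannot enolise further.

Step 8
Reactants: 12 (3R)-5-methoxy-3-methyl-5-oxopentanoic acid [(R)-3-methylglutaric acid monomethyl ester]
Product: 14 (4S)-4-methyloxan-2-one, via hydroxy acid 13 (not isolated)
Conditions: LiBH4, THF, 0 °C to rt; then aq. HCl, rt
Reagents that add atoms: none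
Why: LiBH4 reduces the ester but not the lithium carboxylate (chemoselective hydride reduction) and acidification lactonises the hydroxy acid, so the two arms swap oxidation level while the future C13 centre is untouched.

Step 9
Reactants: 14 (4S)-4-methyloxan-2-one
Product: 16 methyl (3R)-5-iodo-3-methylpentanoate, via silyl ester 15 (not isolated)
Conditions: Me3SiCl, NaI, MeCN, 60 °C; then MeOH, rt
Reagents that add atoms: sodium iodide, [Na+].[I-]; methanol, CO
Why: Iodotrimethylsilane made in the flask should open the lactone by SN2 attack of iodide at the O–CH2 carbon, and methanol converts the silyl ester to the methyl ester (acid-catalysed esterification).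

Step 10
Reactants: 11 (3R,6Z)-7-iodo-2,2-dimethyl-3-(prop-1-en-2-yl)-6-[(trimethylsilyl)methyl]hept-6-enal; 16 methyl (3R)-5-iodo-3-methylpentanoate
Product: 18 methyl (3S,6Z,10R)-3,11,11-trimethyl-12-oxo-10-(prop-1-en-2-yl)-7-[(trimethylsilyl)methyl]dodec-6-enoate, via alkylzinc iodide 17 (not isolated)
Conditions: 16, Zn dust, LiCl, THF, 40 °C; then 11, PdCl2(dppf) (5 mol%), THF, rt to 40 °C
Reagents that add atoms: none
Why: LiCl-assisted zinc insertion gives an ester-tolerant alkylzinc iodide that should couple with the alkenyl iodide with retention of geometry (Negishi sp3–sp2 coupling); the hindered, non-enolisable aldehyde is inert to the organozinc.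

Step 11
Reactants: 18 methyl (3S,6Z,10R)-3,11,11-trimethyl-12-oxo-10-(prop-1-en-2-yl)-7-[(trimethylsilyl)methyl]dodec-6-enoate
Product: 19 methyl (3S,6Z,10R)-12-hydroxy-3,11,11-trimethyl-13-[dimethyl(propan-2-yloxy)silyl]-10-(prop-1-en-2-yl)-7-[(trimethylsilyl)methyl]tridec-6-enoate (both C12 epimers)
Conditions: (i-PrO)Me2SiCH2MgCl (1.3 equiv), THF, −40 to 0 °C; then H2O
Reagents that add atoms: [dimethyl(propan-2-yloxy)silyl]methylmagnesium chloride, CC(C)O[Si](C)(C)C[Mg]Cl
Why: Grignard addition of this hydroxymethyl-anion equivalent is faster at the aldehyde than at the methyl ester at low temperature; the carbinol configuration (C3) is irrelevant because it is oxidised in step 13.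

Step 12
Reactants: 19 methyl (3S,6Z,10R)-12-hydroxy-3,11,11-trimethyl-13-[dimethyl(propan-2-yloxy)silyl]-10-(prop-1-en-2-yl)-7-[(trimethylsilyl)methyl]tridec-6-enoate
Product: 20 methyl (3S,6Z,10R)-12,13-dihydroxy-3,11,11-trimethyl-10-(prop-1-en-2-yl)-7-[(trimethylsilyl)methyl]tridec-6-enoate (both C12 epimers)
Conditions: H2O2 (30%), KF, KHCO3, THF/MeOH, rt
Reagents that add atoms: hydrogen peroxide, OO
Why: Tamao–Fleming oxidation should convert the C–Si(Oi-Pr)Me2 bond to C–OH, while the allylic SiMe3 group (no heteroatom on silicon) and the alkenes do not react.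

Step 13
Reactants: 20 methyl (3S,6Z,10R)-12,13-dihydroxy-3,11,11-trimethyl-10-(prop-1-en-2-yl)-7-[(trimethylsilyl)methyl]tridec-6-enoate
Product: 21 methyl (3S,6Z,10R)-3,11,11-trimethyl-12,13-dioxo-10-(prop-1-en-2-yl)-7-[(trimethylsilyl)methyl]tridec-6-enoate (anhydrous, used at once)
Conditions: (COCl)2, DMSO, CH2Cl2, −78 °C; Et3N, −78 to 0 °C
Reagents that add atoms: none
Why: Double Swern oxidation of the terminal 1,2-diol should give the anhydrous α-ketoaldehyde without C–C cleavage; no enolisable position flanks the dicarbonyl.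

Step 14
Reactants: 21 methyl (3S,6Z,10R)-3,11,11-trimethyl-12,13-dioxo-10-(prop-1-en-2-yl)-7-[(trimethylsilyl)methyl]tridec-6-enoate
Product: 22 methyl (13S)-2α-hydroxy-3-oxolabd-8(17)-en-15-oate
Conditions: SnCl4 (1.2 equiv), 2,6-di-tert-butyl-4-methylpyridine (0.3 equiv), CH2Cl2 (0.005 M), −78 °C; aq. NaHCO3
Reagents that add atoms: none
Why: Proposed new method: SnCl4 chelates the C2/C3 dicarbonyl of 21, the CH2 terminus C1 of the isopropenyl group adds to the aldehyde carbon C2 (Prins addition), the tertiary C10 cation so formed is captured by C9 of the allylsilane, and the β-silyl cation at C8 loses the silyl group to leave only the 8(17)-alkene. The closest known reaction types are the Lewis-acid carbonyl-ene/Prins cyclisation of an aldehyde tethered to the central carbon of a 1,1-disubstituted alkene and carbonyl- or acetal-initiated cation–olefin polycyclisations terminated by allylsilanes (Prins then Hosomi–Sakurai); new is the relay of the Prins cation into a second ring fused across C5–C10. Ring A closes 6-endo-trig at C1=C10 and ring B 6-endo-trig at C8=C9, both through chairs. C2 is set by the chelate, which holds the C2–O bond in the plane of the C3 carbonyl (equatorial, 2α) and away from the axial 4β-methyl, and as the carbon α to the ketone it would also equilibrate to this more stable epimer. C10 is set by the C5 stereocentre through anti addition of C2 and C9 across C1=C10 in the chair–chair fold that keeps the C5 arm equatorial (trans fusion, C20 β), the course known for acid closures of monocyclic precursors that already carry the C5 hydrogen, and C9 by the alkene geometry (C7 trans to C11), which places C11 equatorial. The step needs the nearby isopropenyl group (six-membered ring) to beat the more nucleophilic but remote allylsilane (eight-membered ring) at C2, and ring B closure to beat proton loss from C20 to the C2 oxygen; the weakly basic chelated tin alkoxide, the strong π-nucleophile, the hindered base and high dilution are meant to secure this.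

Step 15
Reactants: 22 methyl (13S)-2α-hydroxy-3-oxolabd-8(17)-en-15-oate
Product: 23 methyl (13S)-2α,3α-dihydroxylabd-8(17)-en-15-oate
Conditions: LiBH(s-Bu)3 (2.5 equiv), THF, −78 °C; then H2O
Reagents that add atoms: none
Why: The bulky hydride should attack the C3 ketone from the equatorial (β) direction, as is usual for 4,4-dimethyl-3-oxo terpenoids (substrate-controlled hydride reduction), giving the axial 3α-alcohol cis to the 2α-hydroxyl; the methyl ester is not reduced at −78 °C.

Step 16
Reactants: 23 methyl (13S)-2α,3α-dihydroxylabd-8(17)-en-15-oate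
Product: 24 methyl (13S)-2α,3α-dihydroxylabd-7-en-15-oate (target)
Conditions: chloro[N,N′-bis(3,5-di-tert-butylsalicylidene)cyclohexane-1,2-diaminato]cobalt, (salen)CoCl (3 mol%), PhSiH3 (6 mol%), benzene, rt
Reagents that add atoms: none
Why: Hydrogen-atom transfer from a cobalt hydride to the exocyclic methylene gives the tertiary C8 radical, and back-transfer from the accessible C7 methylene rather than the hindered C9 methine should move the alkene one position into the ring (radical olefin isomerisation by MHAT).

## Compound list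

1 | (S)-(−)-limonene, (4S)-1-methyl-4-(prop-1-en-2-yl)cyclohex-1-ene | CC1=CC[C@H](CC1)C(C)=C | starting material
2 | (4S)-limonene 1,2-oxide, cis/trans mixture at the epoxide | CC12OC1C[C@H](CC2)C(C)=C | intermediate
3 | (3S)-6-oxo-3-(prop-1-en-2-yl)heptanal | O=CC[C@H](CCC(C)=O)C(C)=C | intermediate
4 | (5S)-7,7-dimethoxy-5-(prop-1-en-2-yl)heptan-2-one | COC(OC)C[C@H](CCC(C)=O)C(C)=C | intermediate
5 | diethyl (5S)-7,7-dimethoxy-5-(prop-1-en-2-yl)hept-1-en-2-yl phosphate (not isolated) | COC(OC)C[C@H](CCC(=C)OP(=O)(OCC)OCC)C(C)=C | intermediate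
6 | (5S)-7,7-dimethoxy-5-(prop-1-en-2-yl)hept-1-yne | COC(OC)C[C@H](CCC#C)C(C)=C | intermediate
7 | [(1Z,5S)-7,7-dimethoxy-5-(prop-1-en-2-yl)-2-[(trimethylsilyl)methyl]hept-1-en-1-yl]copper (not isolated) | COC(OC)C[C@H](CC/C(C[Si](C)(C)C)=C/[Cu])C(C)=C | intermediate
8 | [(2Z,5S)-2-(iodomethylidene)-7,7-dimethoxy-5-(prop-1-en-2-yl)heptyl]trimethylsilane | COC(OC)C[C@H](CC/C(C[Si](C)(C)C)=C/I)C(C)=C | intermediate
9 | (3S,6Z)-7-iodo-3-(prop-1-en-2-yl)-6-[(trimethylsilyl)methyl]hept-6-enal | O=CC[C@H](CC/C(C[Si](C)(C)C)=C/I)C(C)=C | intermediate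
10 | (3S,6Z)-7-iodo-2-methyl-3-(prop-1-en-2-yl)-6-[(trimethylsilyl)methyl]hept-6-enal, both C2 epimers (not isolated) | O=CC(C)[C@H](CC/C(C[Si](C)(C)C)=C/I)C(C)=C | intermediate
11 | (3R,6Z)-7-iodo-2,2-dimethyl-3-(prop-1-en-2-yl)-6-[(trimethylsilyl)methyl]hept-6-enal | O=CC(C)(C)[C@H](CC/C(C[Si](C)(C)C)=C/I)C(C)=C | intermediate
12 | (3R)-5-methoxy-3-methyl-5-oxopentanoic acid, (R)-3-methylglutaric acid monomethyl ester | COC(=O)C[C@H](C)CC(O)=O | starting material
13 | (3S)-5-hydroxy-3-methylpentanoic acid (not isolated) | OC(=O)C[C@@H](C)CCO | intermediate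
14 | (4S)-4-methyloxan-2-one | O=C1C[C@@H](C)CCO1 | intermediate
15 | trimethylsilyl (3R)-5-iodo-3-methylpentanoate (not isolated) | C[Si](C)(C)OC(=O)C[C@@H](C)CCI | intermediate
16 | methyl (3R)-5-iodo-3-methylpentanoate | COC(=O)C[C@@H](C)CCI | intermediate
17 | [(3R)-5-methoxy-3-methyl-5-oxopentyl]zinc iodide (not isolated) | COC(=O)C[C@@H](C)CC[Zn]I | intermediate
18 | methyl (3S,6Z,10R)-3,11,11-trimethyl-12-oxo-10-(prop-1-en-2-yl)-7-[(trimethylsilyl)methyl]dodec-6-enoate | COC(=O)C[C@@H](C)CC/C=C(C[Si](C)(C)C)/CC[C@H](C(C)=C)C(C)(C)C=O | intermediate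
19 | methyl (3S,6Z,10R)-12-hydroxy-3,11,11-trimethyl-13-[dimethyl(propan-2-yloxy)silyl]-10-(prop-1-en-2-yl)-7-[(trimethylsilyl)methyl]tridec-6-enoate, both C12 epimers | COC(=O)C[C@@H](C)CC/C=C(C[Si](C)(C)C)/CC[C@H](C(C)=C)C(C)(C)C(O)C[Si](C)(C)OC(C)C | intermediate
20 | methyl (3S,6Z,10R)-12,13-dihydroxy-3,11,11-trimethyl-10-(prop-1-en-2-yl)-7-[(trimethylsilyl)methyl]tridec-6-enoate, both C12 epimers | COC(=O)C[C@@H](C)CC/C=C(C[Si](C)(C)C)/CC[C@H](C(C)=C)C(C)(C)C(O)CO | intermediate
21 | methyl (3S,6Z,10R)-3,11,11-trimethyl-12,13-dioxo-10-(prop-1-en-2-yl)-7-[(trimethylsilyl)methyl]tridec-6-enoate | COC(=O)C[C@@H](C)CC/C=C(C[Si](C)(C)C)/CC[C@H](C(C)=C)C(C)(C)C(=O)C=O | intermediate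
22 | methyl (13S)-2α-hydroxy-3-oxolabd-8(17)-en-15-oate | COC(=O)C[C@@H](C)CC[C@H]1C(=C)CC[C@H]2C(C)(C)C(=O)[C@H](O)C[C@]12C | intermediate
23 | methyl (13S)-2α,3α-dihydroxylabd-8(17)-en-15-oate | COC(=O)C[C@@H](C)CC[C@H]1C(=C)CC[C@H]2C(C)(C)[C@H](O)[C@H](O)C[C@]12C | intermediate
24 | methyl (13S)-2α,3α-dihydroxylabd-7-en-15-oate | COC(=O)C[C@@H](C)CC[C@H]1C(C)=CC[C@H]2C(C)(C)[C@H](O)[C@H](O)C[C@]12C | target

## Step count and risks

Total step count: 16. Longest linear sequence: 14 (steps 1–7 and 10–16).

**Step 14 (Proposed new method).** After the C1–C2 bond has formed, the tin-bound oxygen on C2 may take a proton from C20 before C9 reaches C10, so the cascade stops at the monocyclic carbonyl-ene stage; the allylsilane may also add to the aldehyde directly. The fallback uses known chemistry: an acetal-initiated cation–olefin cyclisation terminated by the allylsilane, then removal of the ether tether by oxidation and β-elimination. It sets out from 21.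
- 1,3-Propanediol, PPTS and MgSO4 in CH2Cl2 should acetalise only the aldehyde and give methyl (3S,6Z,10R)-12-(1,3-dioxan-2-yl)-3,11,11-trimethyl-12-oxo-10-(prop-1-en-2-yl)-7-[(trimethylsilyl)methyl]dodec-6-enoate F1.
- TiCl4 in CH2Cl2 at −78 °C opens the acetal to an oxocarbenium ion that has no basic oxygen near C20. The same two ring closures should then give methyl (13S)-2α-(3-hydroxypropoxy)-3-oxolabd-8(17)-en-15-oate F2.
- Dess–Martin periodinane oxidises the primary alcohol to methyl (13S)-3-oxo-2α-(3-oxopropoxy)labd-8(17)-en-15-oate F3.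
- DBU in CH2Cl2 eliminates the ether arm (retro-oxa-Michael), and the fallback comes back to the route at 22.

**Step 16.** Hydrogen back-transfer may occur from C9 instead of C7 (giving the 8-ene), or the isomerisation may stop short and leave olefin isomers that are hard to separate. The fallback replaces C17 by regiospecific enol triflate chemistry and sets out from 23.
- 2,2-Dimethoxypropane and PPTS give methyl (13S)-2α,3α-(isopropylidenedioxy)labd-8(17)-en-15-oate F4.
- Ozonolysis (O3, CH2Cl2/MeOH, −78 °C; Me2S) of the only alkene gives methyl (13S)-2α,3α-(isopropylidenedioxy)-8-oxo-17-norlabdan-15-oate F5.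
- KN(SiMe3)2 and PhNTf2 in THF at −78 °C deprotonate the C7 methylene rather than the hindered C9 methine and give methyl (13S)-2α,3α-(isopropylidenedioxy)-8-(trifluoromethylsulfonyloxy)-17-norlabd-7-en-15-oate F6.
- MeMgBr with Fe(acac)3 (cat.) in THF/NMP at −30 °C installs the methyl group and gives methyl (13S)-2α,3α-(isopropylidenedioxy)labd-7-en-15-oate F7.
- Aqueous acetic acid in THF removes the acetonide, and the fallback comes back to the route at 24.

**Step 15.** Facial selectivity of hydride delivery may be poor, with attack from the α face giving the 3β-epimer (trans-diol). The fallback replaces substrate control by catalyst control: an NADPH-dependent ketoreductase (alcohol dehydrogenase class) chosen from a panel for 3α-selectivity, with glucose and glucose dehydrogenase for cofactor recycling, in buffer/DMSO at 30 °C. It sets out from 22 and comes back to the route at 23; no new compound is made (F0).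

Further compounds
F1 | step 14 | methyl (3S,6Z,10R)-12-(1,3-dioxan-2-yl)-3,11,11-trimethyl-12-oxo-10-(prop-1-en-2-yl)-7-[(trimethylsilyl)methyl]dodec-6-enoate | COC(=O)C[C@@H](C)CC/C=C(C[Si](C)(C)C)/CC[C@H](C(C)=C)C(C)(C)C(=O)C1OCCCO1
F2 | step 14 | methyl (13S)-2α-(3-hydroxypropoxy)-3-oxolabd-8(17)-en-15-oate | COC(=O)C[C@@H](C)CC[C@H]1C(=C)CC[C@H]2C(C)(C)C(=O)[C@H](OCCCO)C[C@]12C
F3 | step 14 | methyl (13S)-3-oxo-2α-(3-oxopropoxy)labd-8(17)-en-15-oate | COC(=O)C[C@@H](C)CC[C@H]1C(=C)CC[C@H]2C(C)(C)C(=O)[C@H](OCCC=O)C[C@]12C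
F4 | step 16 | methyl (13S)-2α,3α-(isopropylidenedioxy)labd-8(17)-en-15-oate | COC(=O)C[C@@H](C)CC[C@H]1C(=C)CC[C@H]2C(C)(C)[C@@H]3OC(C)(C)O[C@@H]3C[C@]12C
F5 | step 16 | methyl (13S)-2α,3α-(isopropylidenedioxy)-8-oxo-17-norlabdan-15-oate | COC(=O)C[C@@H](C)CC[C@H]1C(=O)CC[C@H]2C(C)(C)[C@@H]3OC(C)(C)O[C@@H]3C[C@]12C
F6 | step 16 | methyl (13S)-2α,3α-(isopropylidenedioxy)-8-(trifluoromethylsulfonyloxy)-17-norlabd-7-en-15-oate | COC(=O)C[C@@H](C)CC[C@H]1C(OS(=O)(=O)C(F)(F)F)=CC[C@H]2C(C)(C)[C@@H]3OC(C)(C)O[C@@H]3C[C@]12C
F7 | step 16 | methyl (13S)-2α,3α-(isopropylidenedioxy)labd-7-en-15-oate | COC(=O)C[C@@H](C)CC[C@H]1C(C)=CC[C@H]2C(C)(C)[C@@H]3OC(C)(C)O[C@@H]3C[C@]12C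
F0 | step 15 | none | none
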